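**Strategy.** The nine-membered ring is closed late at C3–C4 (ring numbering: C1 = enal carbon, C2 = CH–CHO, C3 = side-chain methine, C4–C5 = CH2CH2, C6 = methyl-bearing olefin carbon; C10 = side-chain stereocentre). The key step exploits that the C2 formyl carbon and the C10 acetoxymethyl oxygen can share a temporary δ-lactone, which makes C3 the triflate-bearing β-carbon of a cyclic enol triflate, and that C4–C5 can arise from the vinyl end of an (E)-1,3-diene. Hydroboration and intramolecular B-alkyl Suzuki–Miyaura coupling join C4 to sp2-C3 and close the carbocycle in one operation; the lactone then steers hydrogen to C3 anti to the homoprenyl group.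

Key step: step 16

Assumption: the lipase in step 3 is taken to acetylate the enantiotopic CH2OH group of diol 4 that leads to (R)-5.

Step 1
Reactants: 1 diethyl malonate; 2 5-bromo-2-methylpent-2-ene
Product: 3 diethyl 2-(4-methylpent-3-en-1-yl)malonate
Conditions: NaOEt, EtOH, reflux (1 in slight excess)
Reagents that add atoms: none
Why: Malonic ester alkylation, in which the sodium enolate of 1 displaces the primary bromide of 2 by SN2 and the excess of 1 should suppress dialkylation.

Step 2
Reactants: 3 diethyl 2-(4-methylpent-3-en-1-yl)malonate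
Product: 4 2-(4-methylpent-3-en-1-yl)propane-1,3-diol
Conditions: LiAlH4, THF, 0 °C → reflux
Reagents that add atoms: none
Why: LiAlH4 reduces both esters to primary alcohols and leaves the trisubstituted alkene untouched, giving the prochiral diol.

Step 3
Reactants: 4 2-(4-methylpent-3-en-1-yl)propane-1,3-diol
Product: 5 (R)-2-(hydroxymethyl)-6-methylhept-5-en-1-yl acetate
Conditions: lipase from Burkholderia cepacia (lipase PS), vinyl acetate, t-BuOMe, rt
Reagents that add atoms: vinyl acetate, C=COC(C)=O
Why: Enzymatic desymmetrization by irreversible lipase-catalysed transesterification, in which the enzyme's active site distinguishes the two enantiotopic CH2OH groups and so sets C10.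

Step 4
Reactants: 5 (R)-2-(hydroxymethyl)-6-methylhept-5-en-1-yl acetate
Product: 6 (S)-2-formyl-6-methylhept-5-en-1-yl acetate
Conditions: Dess–Martin periodinane, CH2Cl2, 0 °C; used at once
Reagents that add atoms: none
Why: Dess–Martin oxidation of the primary alcohol under non-basic conditions should give the α-branched aldehyde without epimerization at C10 or loss of acetate.

Step 5
Reactants: 7 (E)-3-methylpent-2-en-4-yn-1-ol
Product: 8 (E)-3-methylpenta-2,4-dien-1-ol
Conditions: H2 (1 atm), Pd/CaCO3 poisoned with Pb(OAc)2 (Lindlar catalyst), quinoline, EtOAc, rt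
Reagents that add atoms: none
Why: Semihydrogenation on the poisoned palladium surface should stop at the alkene, turning the terminal alkyne into the vinyl group while the (E)-trisubstituted alkene is kept.

Step 6
Reactants: 8 (E)-3-methylpenta-2,4-dien-1-ol
Product: 9 (E)-5-bromo-3-methylpenta-1,3-diene
Conditions: PBr3, Et2O, −20 °C; used cold
Reagents that add atoms: phosphorus tribromide, BrP(Br)Br
Why: Bromination of the primary allylic alcohol through its phosphite ester, the conjugated (E)-dienyl bromide being the preferred allylic isomer.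

Step 7
Reactants: 9 (E)-5-bromo-3-methylpenta-1,3-diene; 10 prop-2-yn-1-ol
Product: 11 (5E)-6-methylocta-5,7-dien-2-yn-1-ol
Conditions: CuI (10 mol %), K2CO3, n-Bu4NI (10 mol %), DMF, rt
Reagents that add atoms: none
Why: Copper-acetylide allylic substitution at the primary terminus of the dienyl bromide forms the skipped enyne; attack at either terminus of the symmetric 3-methylpentadienyl unit gives the same constitution.

Step 8
Reactants: 11 (5E)-6-methylocta-5,7-dien-2-yn-1-ol
Product: 13 (2Z,5E)-2-iodo-6-methylocta-2,5,7-trien-1-ol, via alkenylalane 12 (not isolated)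
Conditions: LiAlH4, AlCl3 (2 mol %), THF, rt; then I2, THF, −78 °C
Reagents that add atoms: iodine, II
Why: trans-Hydroalumination of the propargylic alcohol should place hydride on the alkyne carbon remote from oxygen and aluminium on the one next to CH2O, and iodinolysis with retention then gives the (Z)-iodide that fixes the C9=C1 geometry.

Step 9
Reactants: 13 (2Z,5E)-2-iodo-6-methylocta-2,5,7-trien-1-ol
Product: 14 (2Z,5E)-2-iodo-6-methylocta-2,5,7-trienal
Conditions: MnO2, CH2Cl2, rt
Reagents that add atoms: none
Why: MnO2 oxidizes the allylic alcohol selectively to the α-iodo enal under neutral conditions that should not isomerize the skipped diene.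

Step 10
Reactants: 14 (2Z,5E)-2-iodo-6-methylocta-2,5,7-trienal
Product: 15 (2Z,5E)-2-iodo-1,1-dimethoxy-6-methylocta-2,5,7-triene
Conditions: HC(OMe)3, PPTS (cat.), MeOH, rt
Reagents that add atoms: trimethyl orthoformate, COC(OC)OC
Why: Acid-catalysed acetalization masks the future C1 formyl group against the basic, hydridic and organometallic steps that follow.

Step 11
Reactants: 15 (2Z,5E)-2-iodo-1,1-dimethoxy-6-methylocta-2,5,7-triene
Product: 16 methyl (3E,6E)-3-(dimethoxymethyl)-7-methylnona-3,6,8-trienoate
Conditions: Zn dust, BrCH2CO2Me, THF, 40 °C (gives BrZnCH2CO2Me); then 15, Pd(PPh3)4 (5 mol %), THF, 50 °C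
Reagents that add atoms: methyl bromoacetate, COC(=O)CBr
Why: Zinc inserts into the C–Br bond of methyl bromoacetate to give the Reformatsky reagent, whose Negishi cross-coupling with the alkenyl iodide proceeds with retention of alkene geometry and should give the β,γ-unsaturated ester without conjugation.

Step 12
Reactants: 16 methyl (3E,6E)-3-(dimethoxymethyl)-7-methylnona-3,6,8-trienoate; 6 (S)-2-formyl-6-methylhept-5-en-1-yl acetate
Product: 18 methyl (3E,6E)-2-[(2S)-3-acetoxy-1-hydroxy-2-(4-methylpent-3-en-1-yl)propyl]-3-(dimethoxymethyl)-7-methylnona-3,6,8-trienoate (diastereomer mixture at C2 and the carbinol carbon), via lithium dienolate 17 (not isolated)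
Conditions: LiN(i-Pr)2, THF, −78 °C; then 6; AcOH, −78 °C
Reagents that add atoms: none
Why: Aldol addition of the kinetically formed lithium dienolate through its α-carbon forms the C2–C3 bond, the two new stereocentres are erased in steps 13 and 14, and the cold acidic quench should prevent acetate migration.

Step 13
Reactants: 18 aldol adduct
Product: 19 methyl (3E,6E)-2-[(2S)-3-acetoxy-2-(4-methylpent-3-en-1-yl)propanoyl]-3-(dimethoxymethyl)-7-methylnona-3,6,8-trienoate
Conditions: Dess–Martin periodinane, pyridine, CH2Cl2, 0 °C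
Reagents that add atoms: none
Why: Dess–Martin oxidation converts the secondary alcohol into the ketone of an enolizable β-keto ester, with pyridine buffering the acetic acid so that the acetal survives.

Step 14
Reactants: 19 β-keto ester
Product: 21 (5S)-3-[(2E,5E)-1,1-dimethoxy-6-methylocta-2,5,7-trien-2-yl]-4-hydroxy-5-(4-methylpent-3-en-1-yl)-5,6-dihydro-2H-pyran-2-one, via hydroxy keto ester 20 (not isolated)
Conditions: K2CO3, MeOH, 0 °C → rt; aq. NaH2PO4 work-up
Reagents that add atoms: none
Why: Methanolysis of the acetate frees the primary alcohol, which lactonizes onto the methyl ester to the six-membered β-keto lactone (isolated as its enol), while enolate formation between the carbonyls should protect C10 from epimerization and β-elimination.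

Step 15
Reactants: 21 enolized β-keto lactone
Product: 22 (3S)-5-[(2E,5E)-1,1-dimethoxy-6-methylocta-2,5,7-trien-2-yl]-3-(4-methylpent-3-en-1-yl)-6-oxo-3,6-dihydro-2H-pyran-4-yl trifluoromethanesulfonate
Conditions: PhNTf2, Et3N, DMAP (cat.), CH2Cl2, rt
Reagents that add atoms: N-phenylbis(trifluoromethanesulfonimide), O=S(=O)(N(c1ccccc1)S(=O)(=O)C(F)(F)F)C(F)(F)F
Why: O-Sulfonylation of the vinylogous acid gives the enol triflate, which turns the future C3 into an electrophilic sp2 carbon.

Step 16
Reactants: 22 enol triflate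
Product: 24 (4R,7E,10E)-11-(dimethoxymethyl)-7-methyl-4-(4-methylpent-3-en-1-yl)-3,4,5,6-tetrahydrocyclonona[c]pyran-1(9H)-one (δ-lactone fused to the nine-membered ring across the tetrasubstituted alkene), via B-alkyl borane 23 (not isolated)
Conditions: 9-BBN, THF, 0 °C → rt; then Pd(dppf)Cl2 (20 mol %), AsPh3, Cs2CO3, H2O, DMF/THF, 50 °C, slow addition, 1 mM
Reagents that add atoms: none
Why: 9-BBN adds anti-Markovnikov to the only monosubstituted alkene, the vinyl end of the diene, to give primary borane 23; zerovalent palladium then inserts into the C–OTf bond, the borate formed with Cs2CO3 and water transfers the C4 alkyl group to palladium, and reductive elimination forges C3–C4. The closest known reaction type is the B-alkyl Suzuki–Miyaura macrocyclization used to close (E)-cyclononenes, together with couplings of lactone-derived enol triflates. The nine-membered carbocycle is closed by sp3–sp2 coupling through a ten-membered palladacycle and ends up fused to the pyranone across its C2=C3 double bond. No stereocentre is created, since C3 stays sp2; the lactone fixes the ring-cis geometry at C2=C3, and the C6=C7 and C9=C1 geometries are carried in from 9 and 13. The step needs chemoselective hydroboration, secured by the steric preference of 9-BBN for CH2=CH over three trisubstituted alkenes and the electron-poor enol triflate, and cyclization over oligomerization, secured by slow addition at high dilution. β-Hydride elimination of the alkylpalladium should be held back by the wide-bite-angle ligand dppf.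

Step 17
Reactants: 24 bicyclic dienyl lactone
Product: 25 (4R,4aS,7E,10E,11aS)-11-(dimethoxymethyl)-7-methyl-4-(4-methylpent-3-en-1-yl)-3,4,4a,5,6,9-hexahydrocyclonona[c]pyran-1(11aH)-one
Conditions: SmI2, HMPA, t-BuOH, THF, −78 → −20 °C
Reagents that add atoms: none
Why: Single-electron conjugate reduction places hydrogen on C3 anti to the C10 homoprenyl group, which allylic 1,2-strain with the C3–C4 bond holds pseudoaxial on the lactone, and α-protonation of the resulting dienolate at C2 should give the trans-fused lactone, the more stable C2 epimer.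

Step 18
Reactants: 25 saturated lactone
Product: 27 (2R)-2-[(1S,2S,3E,6E)-3-(dimethoxymethyl)-2-[methoxy(methyl)carbamoyl]-7-methylcyclonona-3,6-dien-1-yl]-6-methylhept-5-en-1-yl acetate, via magnesium alkoxide 26 (not isolated)
Conditions: MeNH(OMe)·HCl, i-PrMgCl, THF, −20 °C; then Ac2O, DMAP (cat.), 0 °C → rt
Reagents that add atoms: N,O-dimethylhydroxylamine hydrochloride, CNOC.Cl; acetic anhydride, CC(=O)OC(C)=O
Why: Aminolysis of the lactone by the chloromagnesium amide gives the open-chain Weinreb amide as its alkoxide, which is acetylated in the same flask before it can relactonize, reinstalling the acetate of the target.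

Step 19
Reactants: 27 acetoxy Weinreb amide
Product: 30 (2R)-2-[(1S,2S,3E,6E)-2,3-diformyl-7-methylcyclonona-3,6-dien-1-yl]-6-methylhept-5-en-1-yl acetate (target), via zirconium hemiaminal 28 (not isolated), via aldehyde acetal 29 (not isolated)
Conditions: Cp2Zr(H)Cl, THF, rt; then 1 M HCl, THF/H2O, 0 °C
Reagents that add atoms: water, O
Why: Cp2Zr(H)Cl reduces the tertiary amide chemoselectively in the presence of the acetate to a stable zirconium hemiaminal, and the aqueous acid then releases the C2 aldehyde and hydrolyses the allylic dimethyl acetal to the C1 enal under conditions mild enough to keep the C2 configuration.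

**Compound list**

1 | diethyl malonate | CCOC(=O)CC(=O)OCC | starting material
2 | 5-bromo-2-methylpent-2-ene | CC(C)=CCCBr | starting material
3 | diethyl 2-(4-methylpent-3-en-1-yl)malonate | CCOC(=O)C(CCC=C(C)C)C(=O)OCC | intermediate
4 | 2-(4-methylpent-3-en-1-yl)propane-1,3-diol | OCC(CCC=C(C)C)CO | intermediate
5 | (R)-2-(hydroxymethyl)-6-methylhept-5-en-1-yl acetate | CC(=O)OC[C@H](CCC=C(C)C)CO | intermediate
6 | (S)-2-formyl-6-methylhept-5-en-1-yl acetate | CC(=O)OC[C@H](CCC=C(C)C)C=O | intermediate
7 | (E)-3-methylpent-2-en-4-yn-1-ol | C#C/C(C)=C/CO | starting material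
8 | (E)-3-methylpenta-2,4-dien-1-ol | C=C/C(C)=C/CO | intermediate
9 | (E)-5-bromo-3-methylpenta-1,3-diene | C=C/C(C)=C/CBr | intermediate
10 | prop-2-yn-1-ol | C#CCO | starting material
11 | (5E)-6-methylocta-5,7-dien-2-yn-1-ol | OCC#CC/C=C(C)/C=C | intermediate
12 | (Z)-alkenylalane of 11 (aluminium on C2 and on oxygen) | [AlH2]OC/C([AlH2])=C/C/C=C(C)/C=C | intermediate (not isolated)
13 | (2Z,5E)-2-iodo-6-methylocta-2,5,7-trien-1-ol | OC/C(I)=C/C/C=C(C)/C=C | intermediate
14 | (2Z,5E)-2-iodo-6-methylocta-2,5,7-trienal | O=C/C(I)=C/C/C=C(C)/C=C | intermediate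
15 | (2Z,5E)-2-iodo-1,1-dimethoxy-6-methylocta-2,5,7-triene | COC(OC)/C(I)=C/C/C=C(C)/C=C | intermediate
16 | methyl (3E,6E)-3-(dimethoxymethyl)-7-methylnona-3,6,8-trienoate | COC(=O)C/C(C(OC)OC)=C\C/C=C(C)/C=C | intermediate
17 | lithium dienolate of 16 | [Li+].COC([O-])=C/C(C(OC)OC)=C\C/C=C(C)/C=C | intermediate (not isolated)
18 | methyl (3E,6E)-2-[(2S)-3-acetoxy-1-hydroxy-2-(4-methylpent-3-en-1-yl)propyl]-3-(dimethoxymethyl)-7-methylnona-3,6,8-trienoate | COC(=O)C(C(O)[C@@H](CCC=C(C)C)COC(C)=O)/C(C(OC)OC)=C\C/C=C(C)/C=C | intermediate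
19 | methyl (3E,6E)-2-[(2S)-3-acetoxy-2-(4-methylpent-3-en-1-yl)propanoyl]-3-(dimethoxymethyl)-7-methylnona-3,6,8-trienoate | COC(=O)C(C(=O)[C@@H](CCC=C(C)C)COC(C)=O)/C(C(OC)OC)=C\C/C=C(C)/C=C | intermediate
20 | methyl (3E,6E)-3-(dimethoxymethyl)-2-[(2S)-3-hydroxy-2-(4-methylpent-3-en-1-yl)propanoyl]-7-methylnona-3,6,8-trienoate | COC(=O)C(C(=O)[C@@H](CCC=C(C)C)CO)/C(C(OC)OC)=C\C/C=C(C)/C=C | intermediate (not isolated)
21 | (5S)-3-[(2E,5E)-1,1-dimethoxy-6-methylocta-2,5,7-trien-2-yl]-4-hydroxy-5-(4-methylpent-3-en-1-yl)-5,6-dihydro-2H-pyran-2-one | O=C1OC[C@H](CCC=C(C)C)C(O)=C1/C(C(OC)OC)=C\C/C=C(C)/C=C | intermediate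
22 | (3S)-5-[(2E,5E)-1,1-dimethoxy-6-methylocta-2,5,7-trien-2-yl]-3-(4-methylpent-3-en-1-yl)-6-oxo-3,6-dihydro-2H-pyran-4-yl trifluoromethanesulfonate | O=C1OC[C@H](CCC=C(C)C)C(OS(=O)(=O)C(F)(F)F)=C1/C(C(OC)OC)=C\C/C=C(C)/C=C | intermediate
23 | B-alkyl-9-BBN borane of 22 (boron on the former terminal CH2) | O=C1OC[C@H](CCC=C(C)C)C(OS(=O)(=O)C(F)(F)F)=C1/C(C(OC)OC)=C\C/C=C(C)/CCB1C2CCCC1CCC2 | intermediate (not isolated)
24 | (4R,7E,10E)-11-(dimethoxymethyl)-7-methyl-4-(4-methylpent-3-en-1-yl)-3,4,5,6-tetrahydrocyclonona[c]pyran-1(9H)-one | O=C1OC[C@H](CCC=C(C)C)C2=C1/C(C(OC)OC)=C\C/C=C(C)/CC2 | intermediate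
25 | (4R,4aS,7E,10E,11aS)-11-(dimethoxymethyl)-7-methyl-4-(4-methylpent-3-en-1-yl)-3,4,4a,5,6,9-hexahydrocyclonona[c]pyran-1(11aH)-one | O=C1OC[C@H](CCC=C(C)C)[C@@H]2CC/C(C)=C/C/C=C(/C(OC)OC)[C@H]21 | intermediate
26 | chloromagnesium alkoxide of the hydroxy Weinreb amide (2S,3S,10R) | Cl[Mg]OC[C@H](CCC=C(C)C)[C@@H]1CC/C(C)=C/C/C=C(/C(OC)OC)[C@H]1C(=O)N(C)OC | intermediate (not isolated)
27 | (2R)-2-[(1S,2S,3E,6E)-3-(dimethoxymethyl)-2-[methoxy(methyl)carbamoyl]-7-methylcyclonona-3,6-dien-1-yl]-6-methylhept-5-en-1-yl acetate | CC(=O)OC[C@H](CCC=C(C)C)[C@@H]1CC/C(C)=C/C/C=C(/C(OC)OC)[C@H]1C(=O)N(C)OC | intermediate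
28 | zirconium hemiaminal of 27 (O–ZrCp2Cl, N(OMe)Me on the former amide carbon) | CC(=O)OC[C@H](CCC=C(C)C)[C@@H]1CC/C(C)=C/C/C=C(/C(OC)OC)[C@H]1C(O[Zr](Cl)(C2C=CC=C2)C2C=CC=C2)N(C)OC | intermediate (not isolated)
29 | (2R)-2-[(1S,2S,3E,6E)-3-(dimethoxymethyl)-2-formyl-7-methylcyclonona-3,6-dien-1-yl]-6-methylhept-5-en-1-yl acetate | CC(=O)OC[C@H](CCC=C(C)C)[C@@H]1CC/C(C)=C/C/C=C(/C(OC)OC)[C@H]1C=O | intermediate (not isolated)
30 | (2R)-2-[(1S,2S,3E,6E)-2,3-diformyl-7-methylcyclonona-3,6-dien-1-yl]-6-methylhept-5-en-1-yl acetate | CC(=O)OC[C@H](CCC=C(C)C)[C@@H]1CC/C(C)=C/C/C=C(/C=O)[C@H]1C=O | target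

**Step count.** Total: 19 steps. Longest linear sequence: 15 steps (7 → 30, steps 5–19).

**Steps most likely to fail**

Step 16 (ring closure). Intermolecular coupling and protodeboronation may outrun closure, because the tetrasubstituted lactone alkene, the adjacent C9=C1 alkene and the (E)-C6=C7 alkene together stiffen and strain the forming ring. The fallback changes the order of ring construction. It sets out from keto ester 19, which is triflated under non-chelating conditions (Tf2O, aqueous Me4NOH, toluene) to the acyclic (E)-enol triflate F1, with the ester cis to C10. Hydroboration with 9-BBN gives its B-alkyl borane F2, which is coupled under the conditions of step 16 to the monocyclic triene ester F3; this ring closes without the constraint of the pyranone. K2CO3 in MeOH then removes the acetate to give hydroxy ester F4, which lactonizes to 24, where the fallback rejoins the route.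

Step 17 (conjugate reduction). Electron transfer to the hindered tetrasubstituted enoate may be sluggish, hydrogen may reach C3 with poor facial selectivity, or the dienolate may be protonated at C9 with migration of the double bond. The fallback replaces electron transfer by two-electron hydride delivery. It sets out from 24: a copper hydride generated from [1,3-bis(2,6-diisopropylphenyl)imidazol-2-ylidene]CuCl, NaOt-Bu and polymethylhydrosiloxane with t-BuOH in toluene should add hydride to C3 from the same open face, and the copper enolate is protonated at C2. It returns to 25 without any new isolated compound.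

Step 12 (aldol). Base-induced β-elimination of acetate from the α-branched aldehyde, or acetyl migration to the new alkoxide, may erode the addition. The fallback moves the C2–C3 bond formation to the carboxylic acid oxidation level. It sets out from 5, which is oxidized (TEMPO, PhI(OAc)2, MeCN/H2O) to acetoxy acid F5 and activated with carbonyldiimidazole to acyl imidazole F6. C-Acylation of lithium dienolate 17 (crossed Claisen condensation, with a second equivalent of LiN(SiMe3)2 to absorb the acidic product) then gives keto ester 19 directly, where it rejoins the route; aldehyde 6 and step 13 are bypassed.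

**Further compounds**

F1 | step 16 | methyl (2E,4S)-4-(acetoxymethyl)-2-[(2E,5E)-1,1-dimethoxy-6-methylocta-2,5,7-trien-2-yl]-8-methyl-3-(trifluoromethanesulfonyloxy)nona-2,7-dienoate | COC(=O)/C(/C(C(OC)OC)=C\C/C=C(C)/C=C)=C(/OS(=O)(=O)C(F)(F)F)[C@@H](CCC=C(C)C)COC(C)=O
F2 | step 16 | B-alkyl-9-BBN borane of F1 | COC(=O)/C(/C(C(OC)OC)=C\C/C=C(C)/CCB1C2CCCC1CCC2)=C(/OS(=O)(=O)C(F)(F)F)[C@@H](CCC=C(C)C)COC(C)=O
F3 | step 16 | methyl (5E)-2-[(2R)-1-acetoxy-6-methylhept-5-en-2-yl]-9-(dimethoxymethyl)-5-methylcyclonona-1,5,8-triene-1-carboxylate (ring-cis at C1=C2 and C8=C9) | COC(=O)/C1=C(\[C@@H](CCC=C(C)C)COC(C)=O)CC/C(C)=C/C/C=C1/C(OC)OC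
F4 | step 16 | methyl (5E)-9-(dimethoxymethyl)-2-[(2R)-1-hydroxy-6-methylhept-5-en-2-yl]-5-methylcyclonona-1,5,8-triene-1-carboxylate | COC(=O)/C1=C(\[C@@H](CCC=C(C)C)CO)CC/C(C)=C/C/C=C1/C(OC)OC
F0 | step 17 | none | none
F5 | step 12 | (S)-2-(acetoxymethyl)-6-methylhept-5-enoic acid | CC(=O)OC[C@H](CCC=C(C)C)C(=O)O
F6 | step 12 | (S)-2-(1H-imidazole-1-carbonyl)-6-methylhept-5-en-1-yl acetate | CC(=O)OC[C@H](CCC=C(C)C)C(=O)n1ccnc1
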